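## Retrosynthetic overview

1. Feature used: in ring C the adjacent carbons C3 (C–O) and C4 (C=O) are both at carbonyl oxidation level. They are already linked the long way round through C4a–C8a–O1–C2, so the C3–C4 bond can be made from two formyl groups by umpolung of one of them.
2. End game (retro): C5–OH from C5–OMe (chelation-directed BCl3), C3–OMe from the flavonol, and the flavonol from the trans-dihydroflavonol by dehydrogenation, which erases both sp3 centres.
3. Key disconnection C3–C4: the dihydroflavonol comes from an aryl/aliphatic dialdehyde by carbene-catalysed intramolecular crossed benzoin, with the aryl formyl carbon (C4) as the acyl-anion donor.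
4. The dialdehyde comes from the diol, and the diol from the ester aldehyde. The ester aldehyde is made by O1–C2 Williamson union of 2-hydroxy-3,4,5,6-tetramethoxybenzaldehyde (two steps from 1,2,3,4-tetramethoxybenzene) with methyl α-bromo(3-methoxyphenyl)acetate.
5. Ring order: rings A and B are bought as arenes, and ring C is the only ring formed, in the key step.

Key step: step 7

Remark: the target has no stereocentre, so all chiral intermediates are used as racemates. The methyl ester of 3-methoxyphenylacetic acid is taken as the purchased form of that building block.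

## Route

Step 1
Reactants: 1 1,2,3,4-tetramethoxybenzene
Product: 4 2,3,4,5-tetramethoxyphenol, via 2,3,4,5-tetramethoxyphenyllithium 2 (not isolated), via lithium aryltrimethoxyborate 3 (not isolated)
Conditions: n-BuLi, TMEDA, THF, 0 °C; B(OMe)3, −78 °C to rt; AcOH, 30% aq. H2O2, 0 °C to rt
Reagents that add atoms: hydrogen peroxide, OO
Why: Directed ortho-metalation (the two free ring positions of 1 are equivalent and each lies next to a methoxy group), borate trapping and peroxide-induced aryl migration from boron to oxygen should give the phenol in one flask, with the acetic acid buffer protecting the electron-rich phenol from over-oxidation.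

Step 2
Reactants: 4 2,3,4,5-tetramethoxyphenol
Product: 5 2-hydroxy-3,4,5,6-tetramethoxybenzaldehyde
Conditions: MgCl2, Et3N, (CH2O)n, MeCN, reflux; 1 M HCl work-up
Reagents that add atoms: formaldehyde (as paraformaldehyde), C=O
Why: In this Casnati–Skattebøl ortho-formylation the magnesium phenoxide delivers formaldehyde to the only free ring carbon, ortho to the OH, and a second formaldehyde accepts hydride from the benzylic alkoxide to give the salicylaldehyde.

Step 3
Reactants: 6 methyl (3-methoxyphenyl)acetate
Product: 7 racemic methyl 2-bromo-2-(3-methoxyphenyl)acetate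
Conditions: NBS, 2,2'-azobis(2-methylpropionitrile) (5 mol %), PhCF3, reflux
Reagents that add atoms: N-bromosuccinimide, O=C1CCC(=O)N1Br
Why: In this Wohl–Ziegler bromination hydrogen abstraction is fastest at the benzylic C–H next to the ester, the non-polar medium suppresses ionic bromination of the anisole ring, and the new centre is racemic and is erased in step 8.

Step 4
Reactants: 5 2-hydroxy-3,4,5,6-tetramethoxybenzaldehyde; 7 racemic methyl 2-bromo-2-(3-methoxyphenyl)acetate
Product: 8 racemic methyl 2-(2-formyl-3,4,5,6-tetramethoxyphenoxy)-2-(3-methoxyphenyl)acetate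
Conditions: K2CO3, DMF, rt
Reagents that add atoms: none
Why: In this Williamson ether synthesis the acidic salicylaldehyde phenoxide displaces the doubly activated secondary bromide by SN2 to form O1–C2, and a carbonate base at room temperature avoids aldol closure of the product to a benzofuran.

Step 5
Reactants: 8 racemic methyl 2-(2-formyl-3,4,5,6-tetramethoxyphenoxy)-2-(3-methoxyphenyl)acetate
Product: 9 racemic 2-[2-(hydroxymethyl)-3,4,5,6-tetramethoxyphenoxy]-2-(3-methoxyphenyl)ethan-1-ol
Conditions: LiAlH4, THF, 0 °C; aqueous NaOH work-up
Reagents that add atoms: none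
Why: Hydride reduction of the ester and the aryl aldehyde in one operation outruns any enolate chemistry and leaves the aryl methyl ethers and the benzylic aryl ether untouched.

Step 6
Reactants: 9 racemic 2-[2-(hydroxymethyl)-3,4,5,6-tetramethoxyphenoxy]-2-(3-methoxyphenyl)ethan-1-ol
Product: 10 racemic 2,3,4,5-tetramethoxy-6-[1-(3-methoxyphenyl)-2-oxoethoxy]benzaldehyde
Conditions: Dess–Martin periodinane (2.4 equiv), CH2Cl2, 0 °C to rt; aq. Na2S2O3/NaHCO3 wash; used at once without chromatography
Reagents that add atoms: none
Why: Dess–Martin oxidation takes the primary and the benzylic alcohol to the aldehyde level without added base, which spares the easily enolised C2–H and avoids the benzylic chloride formation that activated-DMSO methods risk with so electron-rich a benzylic alcohol.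

Step 7
Reactants: 10 racemic 2,3,4,5-tetramethoxy-6-[1-(3-methoxyphenyl)-2-oxoethoxy]benzaldehyde
Product: 12 racemic (2R*,3R*)-trans-3-hydroxy-5,6,7,8-tetramethoxy-2-(3-methoxyphenyl)chroman-4-one, via Breslow enaminol 11 (not isolated)
Conditions: 2-(pentafluorophenyl)-6,7-dihydro-5H-pyrrolo[2,1-c][1,2,4]triazol-2-ium tetrafluoroborate (15 mol %), iPr2NEt (20 mol %), 4 Å MS, CH2Cl2 (0.02 M), Ar, rt to 40 °C
Reagents that add atoms: none
Why: iPr2NEt frees the triazolylidene, which adds reversibly to the aryl formyl carbon (C4); proton transfer gives Breslow enaminol 11, its nucleophilic C4 attacks the aliphatic formyl carbon (C3), and collapse of the adduct restores the C4 ketone and releases the carbene. The closest known reaction types are the azolium-catalysed intramolecular crossed benzoin of 2-(2-oxoalkoxy)benzaldehydes to 3-hydroxychroman-4-ones and the intermolecular cross-benzoin in which α-branched, α-heteroatom-substituted aliphatic aldehydes act only as acceptors towards aromatic acyl-anion donors. Ring C closes in the 6-exo-trig mode across the C4a–C8a–O1–C2 tether. C3 is the only new stereocentre: it lies α to the new ketone and equilibrates through the C3–C4 enediol under the amine base, so the C2 aryl group should steer it to the diequatorial 2,3-trans isomer, and any cis isomer is equally useful because both centres become sp2 in step 8. The step needs donor/acceptor chemoselectivity, since an enaminol raised at C3 would expel the O1 aryloxide (internal redox) and cut the tether instead of closing the ring; the substrate should secure it because the aliphatic formyl group sits on a tertiary carbon walled in by ring B and the hexasubstituted ring A (slow enaminol formation) while its α-oxygen makes it the better electrophile, and because the ortho-alkoxy groups favour the carbene adduct of the aryl aldehyde, which the reversibly adding N-C6F5 carbene can funnel into the fast six-ring closure. The weak amine base and high dilution hold back enolisation at C2, the competing five-ring aldol of C2 onto the aryl formyl group and intermolecular coupling.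

Step 8
Reactants: 12 racemic trans-3-hydroxy-5,6,7,8-tetramethoxy-2-(3-methoxyphenyl)chroman-4-one
Product: 14 3-hydroxy-5,6,7,8-tetramethoxy-2-(3-methoxyphenyl)-4H-chromen-4-one, via chroman-3,4-dione 13 (not isolated)
Conditions: I2 (20 mol %), DMSO, 100 °C
Reagents that add atoms: none
Why: In this I2/DMSO dehydrogenation (the method used for flavanones and dihydroflavonols) iodine oxidises the enediol tautomer of the acyloin to dione 13, which tautomerises through its acidic C2–H to the conjugated 3-hydroxychromone while DMSO re-oxidises HI to I2.

Step 9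
Reactants: 14 3-hydroxy-5,6,7,8-tetramethoxy-2-(3-methoxyphenyl)-4H-chromen-4-one
Product: 15 3,5,6,7,8-pentamethoxy-2-(3-methoxyphenyl)-4H-chromen-4-one
Conditions: MeI, K2CO3, acetone, reflux
Reagents that add atoms: iodomethane, CI
Why: Williamson O-methylation of the acidic enolic C3–OH, the only free hydroxyl in the molecule, is unambiguous.

Step 10
Reactants: 15 3,5,6,7,8-pentamethoxy-2-(3-methoxyphenyl)-4H-chromen-4-one
Product: 17 Emmaosunin [5-hydroxy-3,6,7,8-tetramethoxy-2-(3-methoxyphenyl)-4H-chromen-4-one], via C5-O dichloroboryl chelate 16 (not isolated)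
Conditions: BCl3 (1.2 equiv, 1 M in CH2Cl2), CH2Cl2, −78 to 0 °C; then H2O
Reagents that add atoms: none
Why: In this chelation-directed ether cleavage BCl3 binds the C4 carbonyl and the peri C5 oxygen in a six-membered chelate and chloride removes that methyl group by SN2, whereas the C3 methoxy group could form only a strained five-membered chelate and the remaining methoxy groups have no carbonyl partner.

## Compound list

1 | 1,2,3,4-tetramethoxybenzene | COc1ccc(OC)c(OC)c1OC | starting material
2 | 2,3,4,5-tetramethoxyphenyllithium (not isolated) | [Li]c1cc(OC)c(OC)c(OC)c1OC | intermediate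
3 | lithium trimethoxy(2,3,4,5-tetramethoxyphenyl)borate (not isolated) | [Li+].COc1cc([B-](OC)(OC)OC)c(OC)c(OC)c1OC | intermediate
4 | 2,3,4,5-tetramethoxyphenol | COc1cc(O)c(OC)c(OC)c1OC | intermediate
5 | 2-hydroxy-3,4,5,6-tetramethoxybenzaldehyde | COc1c(O)c(C=O)c(OC)c(OC)c1OC | intermediate
6 | methyl (3-methoxyphenyl)acetate | COC(=O)Cc1cccc(OC)c1 | starting material
7 | racemic methyl 2-bromo-2-(3-methoxyphenyl)acetate | COC(=O)C(Br)c1cccc(OC)c1 | intermediate
8 | racemic methyl 2-(2-formyl-3,4,5,6-tetramethoxyphenoxy)-2-(3-methoxyphenyl)acetate | COC(=O)C(Oc1c(C=O)c(OC)c(OC)c(OC)c1OC)c1cccc(OC)c1 | intermediate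
9 | racemic 2-[2-(hydroxymethyl)-3,4,5,6-tetramethoxyphenoxy]-2-(3-methoxyphenyl)ethan-1-ol | COc1cccc(C(CO)Oc2c(CO)c(OC)c(OC)c(OC)c2OC)c1 | intermediate
10 | racemic 2,3,4,5-tetramethoxy-6-[1-(3-methoxyphenyl)-2-oxoethoxy]benzaldehyde (key-step precursor) | COc1cccc(C(C=O)Oc2c(C=O)c(OC)c(OC)c(OC)c2OC)c1 | intermediate
11 | Breslow enaminol of the aryl formyl group of 10 with the N-pentafluorophenyl pyrrolotriazolylidene (not isolated) | COc1cccc(C(C=O)Oc2c(C(O)=C3N(c4c(F)c(F)c(F)c(F)c4F)N=C4CCCN34)c(OC)c(OC)c(OC)c2OC)c1 | intermediate
12 | racemic trans-3-hydroxy-5,6,7,8-tetramethoxy-2-(3-methoxyphenyl)chroman-4-one (2R,3R enantiomer drawn; key-step product) | COc1cccc(c1)[C@@H]1[C@H](C(=O)c2c(OC)c(OC)c(OC)c(OC)c2O1)O | intermediate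
13 | racemic 5,6,7,8-tetramethoxy-2-(3-methoxyphenyl)chroman-3,4-dione (not isolated) | COc1cccc(C2Oc3c(OC)c(OC)c(OC)c(OC)c3C(=O)C2=O)c1 | intermediate
14 | 3-hydroxy-5,6,7,8-tetramethoxy-2-(3-methoxyphenyl)-4H-chromen-4-one | COc1cccc(-c2oc3c(OC)c(OC)c(OC)c(OC)c3c(=O)c2O)c1 | intermediate
15 | 3,5,6,7,8-pentamethoxy-2-(3-methoxyphenyl)-4H-chromen-4-one | COc1cccc(-c2oc3c(OC)c(OC)c(OC)c(OC)c3c(=O)c2OC)c1 | intermediate
16 | 5-(dichloroboryloxy)-3,6,7,8-tetramethoxy-2-(3-methoxyphenyl)-4H-chromen-4-one, boron chelated to the C4 carbonyl (not isolated) | COc1cccc(-c2oc3c(OC)c(OC)c(OC)c(OB(Cl)Cl)c3c(=O)c2OC)c1 | intermediate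
17 | Emmaosunin, 5-hydroxy-3,6,7,8-tetramethoxy-2-(3-methoxyphenyl)-4H-chromen-4-one | COc1cccc(-c2oc3c(OC)c(OC)c(OC)c(O)c3c(=O)c2OC)c1 | target

## Step count

- Total step count: 10.
- Longest linear sequence: 9 steps (steps 1, 2, 4, 5, 6, 7, 8, 9, 10, from 1).

## Steps most likely to fail

**1. Step 7**

What may go wrong:
- The carbene may engage the aliphatic formyl group first, with loss of the O1 aryloxide and cleavage of the tether.
- The doubly ortho-substituted, electron-rich aryl aldehyde may pass only slowly from carbene adduct to enaminol.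
- Amine-induced enolisation at C2 may divert material into the five-ring aldol manifold.

The fallback builds ring C by acyl transfer and cyclodehydration (bonds C2–C3 and O1–C2, no umpolung). It sets out from 4 and comes back at 15. Phenol 4 is C-acylated at its only free ring position with methoxyacetic acid in BF3·OEt2 at 80 °C to give 1-(2-hydroxy-3,4,5,6-tetramethoxyphenyl)-2-methoxyethan-1-one F1. This is O-acylated with 3-methoxybenzoyl chloride in pyridine to 2-(methoxyacetyl)-3,4,5,6-tetramethoxyphenyl 3-methoxybenzoate F2. Baker–Venkataraman rearrangement (KOH, pyridine, 50 °C) then gives 1-(2-hydroxy-3,4,5,6-tetramethoxyphenyl)-2-methoxy-3-(3-methoxyphenyl)propane-1,3-dione F3. Cyclodehydration (catalytic H2SO4, AcOH, 100 °C) delivers 15, after which step 10 follows unchanged.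

**2. Step 6**

What may go wrong:
- The α-aryl-α-aryloxy aldehyde enolises readily, so it may be eroded during oxidation and work-up by further oxidation at C2 or by aldol closure onto the aryl formyl group.
- The half-oxidised hydroxy aldehyde may close to a seven-membered lactol that is oxidised on to a lactone.

The fallback reaches the aliphatic aldehyde by partial reduction instead of oxidation. It sets out from 8 and comes back at 10. The aryl aldehyde of 8 is masked with HC(OMe)3 and catalytic p-toluenesulfonic acid in MeOH as methyl 2-[2-(dimethoxymethyl)-3,4,5,6-tetramethoxyphenoxy]-2-(3-methoxyphenyl)acetate F4. i-Bu2AlH in toluene at −78 °C stops at the aldehyde level, because the α-aryloxy group stabilises the tetrahedral aluminium adduct until the quench. This gives 2-[2-(dimethoxymethyl)-3,4,5,6-tetramethoxyphenoxy]-2-(3-methoxyphenyl)acetaldehyde F5. The very labile acetal of the electron-rich benzaldehyde is then removed with catalytic pyridinium p-toluenesulfonate in wet acetone at rt to give 10.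

**3. Step 10**

What may go wrong:
- The Lewis acid may also cleave the C3 methoxy group through the C4 carbonyl.
- Once the C5 oxygen carries boron, the neighbouring C6 methoxy group may be cleaved as well, so selectivity may be lost before conversion is complete.

The fallback inverts the order, so that no C3 methyl ether is present during the Lewis acid step. It sets out from 14 and comes back at 17. Flavonol 14 is treated with BCl3 (2.5 equiv, the first equivalent being taken up by the C3–OH) in CH2Cl2 at −78 to 0 °C to give 3,5-dihydroxy-6,7,8-trimethoxy-2-(3-methoxyphenyl)-4H-chromen-4-one F6. One equivalent of MeI with K2CO3 in acetone at rt then methylates the more acidic C3–OH, while the C5–OH, tied to the C4 carbonyl by a strong hydrogen bond, stays free. This gives 17 directly.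

## Further compounds

F1 | step 7 | 1-(2-hydroxy-3,4,5,6-tetramethoxyphenyl)-2-methoxyethan-1-one | COCC(=O)c1c(O)c(OC)c(OC)c(OC)c1OC
F2 | step 7 | 2-(methoxyacetyl)-3,4,5,6-tetramethoxyphenyl 3-methoxybenzoate | COCC(=O)c1c(OC(=O)c2cccc(OC)c2)c(OC)c(OC)c(OC)c1OC
F3 | step 7 | racemic 1-(2-hydroxy-3,4,5,6-tetramethoxyphenyl)-2-methoxy-3-(3-methoxyphenyl)propane-1,3-dione | COC(C(=O)c1cccc(OC)c1)C(=O)c1c(O)c(OC)c(OC)c(OC)c1OC
F4 | step 6 | racemic methyl 2-[2-(dimethoxymethyl)-3,4,5,6-tetramethoxyphenoxy]-2-(3-methoxyphenyl)acetate | COC(=O)C(Oc1c(C(OC)OC)c(OC)c(OC)c(OC)c1OC)c1cccc(OC)c1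
F5 | step 6 | racemic 2-[2-(dimethoxymethyl)-3,4,5,6-tetramethoxyphenoxy]-2-(3-methoxyphenyl)acetaldehyde | COc1cccc(C(C=O)Oc2c(C(OC)OC)c(OC)c(OC)c(OC)c2OC)c1
F6 | step 10 | 3,5-dihydroxy-6,7,8-trimethoxy-2-(3-methoxyphenyl)-4H-chromen-4-one | COc1cccc(-c2oc3c(OC)c(OC)c(OC)c(O)c3c(=O)c2O)c1
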